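**Retrosynthetic overview**
- The target is opened at the C8 ester (Yamaguchi acylation with the dienoic acid) and at two acid-labile masks: a silyl ester at C5 and a diethyl acetal of the acrolein.
- The C4–acrolein bond comes from 1,4-addition of an α-acrolein-anion cuprate to a cross-conjugated dienone, anti to the angular methyl; the C8 hydroxyl comes from γ-oxidation of the trienol ether of that dienone.
- The dienone comes from a cis-2-decalone by double dehydrogenation; the C5 carboxyl is grown from the former carvone carbonyl (enol triflate, carbonylation, reduction, equilibration), and the carvone isopropenyl group is excised once it has done its job.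
- Ring B is bought as the ring of (R)-carvone; ring A is formed second, by a Lewis-acid Diels–Alder reaction of carvone with a 2-silyloxybutadiene, which sets the quaternary C4a.
- The side chain comes from (S)-1-bromo-2-methylbutane and methyl (R)-lactate triflate (coupling with inversion), then one-pot reduction/vinylogous Horner–Wadsworth–Emmons olefination.

Assumption: all decalin intermediates carry the target's locants (C1=C8a enone CH, C2 ketone, C4 side-chain carbon, C4a methyl carbon, C5 carboxyl carbon, C8 oxygenated carbon), and 2-bromo-3,3-diethoxyprop-1-ene and triethyl 4-phosphonocrotonate are bought.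

**Route**

Step 1
Reactants: 1 but-3-en-2-one
Product: 2 2-(tert-butyldimethylsilyloxy)buta-1,3-diene
Conditions: TBSOTf, Et3N, Et2O, 0 °C
Reagents that add atoms: tert-butyldimethylsilyl trifluoromethanesulfonate, CC(C)(C)[Si](C)(C)OS(=O)(=O)C(F)(F)F
Why: Soft enolisation and O-silylation of the enone gives the 2-silyloxy diene; no stereocentre is involved.

Step 2
Reactants: 2 2-(tert-butyldimethylsilyloxy)buta-1,3-diene; 3 (R)-(−)-carvone
Product: 4 (4aR,7R,8aS)-2-(tert-butyldimethylsilyloxy)-4a-methyl-7-(prop-1-en-2-yl)-4,4a,6,7,8,8a-hexahydronaphthalen-5(1H)-one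
Conditions: EtAlCl2 (0.3 equiv), 2 (2.5 equiv), toluene, −20 °C → rt; Et3N quench
Reagents that add atoms: none
Why: In this Lewis-acid-catalysed Diels–Alder reaction the nucleophilic CH2 terminus of the diene bonds to the enone β-carbon and the diene adds cis across C2=C3 of carvone on the face anti to the isopropenyl group, which forms ring A and sets the quaternary C4a (Me, 8a-H and isopropenyl all cis).

Step 3
Reactants: 4 Diels–Alder adduct
Product: 5 (4aR,7R,8aS)-2-(tert-butyldimethylsilyloxy)-4a-methyl-7-(prop-1-en-2-yl)-1,4,4a,7,8,8a-hexahydronaphthalen-5-yl trifluoromethanesulfonate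
Conditions: KN(SiMe3)2, THF, −78 °C; PhNTf2, −78 → 0 °C
Reagents that add atoms: N-phenylbis(trifluoromethanesulfonimide), O=S(=O)(N(c1ccccc1)S(=O)(=O)C(F)(F)F)C(F)(F)F
Why: The C5 ketone can enolise only toward C6 (C4a is quaternary) and the enolate is O-triflated, while the silyl enol ether keeps C2 masked.

Step 4
Reactants: 5 enol triflate
Product: 6 methyl (4aR,7R,8aS)-2-(tert-butyldimethylsilyloxy)-4a-methyl-7-(prop-1-en-2-yl)-1,4,4a,7,8,8a-hexahydronaphthalene-5-carboxylate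
Conditions: CO (1 atm), MeOH, Pd(OAc)2 (5 mol%), PPh3, Et3N, DMF, 60 °C
Reagents that add atoms: carbon monoxide, [C-]#[O+]; methanol, CO
Why: Palladium-catalysed methoxycarbonylation of a vinyl triflate (oxidative addition, CO insertion, methanolysis) works well next to quaternary centres.

Step 5
Reactants: 6 unsaturated methyl ester
Product: 8 (4aR,5R,7R,8aS)-4a-methyl-2-oxo-7-(prop-1-en-2-yl)decahydronaphthalene-5-carboxylic acid, via saturated methyl ester 7 (not isolated)
Conditions: Mg, MeOH, 0 °C → rt; NaOMe, 60 °C; H2O, 75 °C; then 2 M HCl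
Reagents that add atoms: water, O
Why: Dissolving-metal conjugate reduction of the enoate is followed by methoxide equilibration of the ester to the equatorial 5β epimer in the chair locked by the equatorial C7 isopropenyl group (this sets C5 cis to the angular methyl), then saponification and cleavage of the silyl enol ether.

Step 6
Reactants: 8 isopropenyl keto acid
Product: 9 (4aR,5R,8aS)-4a-methyl-2-oxodecahydronaphthalene-5-carboxylic acid
Conditions: O3, MeOH, −78 °C; then FeSO4·7H2O, PhSH, −78 °C → rt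
Reagents that add atoms: none
Why: Ozonolysis in methanol gives the α-methoxy hydroperoxide, divalent iron reduces it to an alkoxy radical that loses methyl acetate by β-scission, and the C7 radical takes a hydrogen atom from PhSH (dealkenylative hydrogenation), removing the controlling group after C4a and C5 are fixed.

Step 7
Reactants: 9 cis-decalone acid
Product: 10 (4aS,5R)-4a-methyl-2-oxo-2,4a,5,6,7,8-hexahydronaphthalene-5-carboxylic acid
Conditions: IBX (3.5 equiv), DMSO, 80 °C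
Reagents that add atoms: none
Why: IBX dehydrogenates the ketone on both α,β-sides through its enol forms to give the cross-conjugated dienone, leaving C4a and C5 untouched.

Step 8
Reactants: 10 dienone acid
Product: 12 (4aS,5R,8S)-8-hydroxy-4a-methyl-2-oxo-2,4a,5,6,7,8-hexahydronaphthalene-5-carboxylic acid, via bis-silyl trienol ether 11 (not isolated)
Conditions: TBSOTf, Et3N, CH2Cl2, 0 °C; volatiles removed; mCPBA, NaHCO3, CH2Cl2, −20 °C; aq. citric acid, THF
Reagents that add atoms: 3-chloroperbenzoic acid, OOC(=O)c1cccc(Cl)c1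
Why: C8 is the only enolisable position of the dienone, and the peracid attacks the trienol ether at C8 axially on the β face (vinylogous Rubottom oxidation, as in the 6β-hydroxylation of steroidal dienol ethers), setting C8 cis to the angular methyl.

Step 9
Reactants: 12 hydroxy dienone acid
Product: 13 (4R,4aS,5R,8S)-4-(3,3-diethoxyprop-1-en-2-yl)-8-hydroxy-4a-methyl-2-oxo-2,3,4,4a,5,6,7,8-octahydronaphthalene-5-carboxylic acid
Conditions: 2-bromo-3,3-diethoxyprop-1-ene, n-BuLi, Et2O, −78 °C; CuI, −40 °C (4 equiv of cuprate); then 12, THF, −78 → −30 °C; aq. NH4Cl, then pH 4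
Reagents that add atoms: 2-bromo-3,3-diethoxyprop-1-ene, C=C(Br)C(OCC)OCC
Why: Conjugate addition of the Gilman cuprate (an α-acrolein anion equivalent; the first equivalents deprotonate CO2H and OH) occurs at the unsubstituted β-carbon C4 of the cross-conjugated dienone, anti to the axial angular methyl, which sets C4 and returns the C1=C8a enone on protonation.

Step 10
Reactants: 14 methyl (R)-lactate
Product: 15 methyl (R)-2-(trifluoromethanesulfonyloxy)propanoate
Conditions: Tf2O, 2,6-lutidine, CH2Cl2, −78 → 0 °C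
Reagents that add atoms: trifluoromethanesulfonic anhydride, O=S(=O)(OS(=O)(=O)C(F)(F)F)C(F)(F)F
Why: O-sulfonylation of the alcohol leaves the stereocentre untouched.

Step 11
Reactants: 15 lactate triflate; 16 (S)-1-bromo-2-methylbutane
Product: 18 methyl (2R,4S)-2,4-dimethylhexanoate, via (S)-2-methylbutylmagnesium bromide 17 (not isolated)
Conditions: 16, Mg, THF, 40 °C; then 15, ZnCl2 (5 mol%), THF, 0 °C
Reagents that add atoms: none
Why: The zinc-catalysed sp3–sp3 coupling of the Grignard reagent with the α-triflyloxy ester is an SN2 displacement with clean inversion, so C2 becomes R while the β-stereocentre of the Grignard reagent is unaffected.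

Step 12
Reactants: 18 methyl (2R,4S)-2,4-dimethylhexanoate
Product: 20 ethyl (2E,4E,6R,8S)-6,8-dimethyldeca-2,4-dienoate, via (2R,4S)-2,4-dimethylhexanal 19 (not isolated)
Conditions: i-Bu2AlH, CH2Cl2, −78 °C; then triethyl 4-phosphonocrotonate/LiN(SiMe3)2, THF, −78 → 0 °C
Reagents that add atoms: triethyl 4-phosphonocrotonate, CCOC(=O)/C=C/CP(=O)(OCC)OCC
Why: Half-reduction to the aluminium hemiacetal and in situ vinylogous Horner–Wadsworth–Emmons olefination avoids handling the epimerisable α-branched aldehyde and gives the (2E,4E)-dienoate.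

Step 13
Reactants: 20 ethyl dienoate
Product: 21 (2E,4E,6R,8S)-6,8-dimethyldeca-2,4-dienoic acid
Conditions: LiOH, THF/MeOH/H2O, rt; then 1 M HCl
Reagents that add atoms: lithium hydroxide, [Li+].[OH-]
Why: Saponification of the ethyl ester does not touch the γ- and ε-stereocentres.

Step 14
Reactants: 13 hydroxy acid acetal; 21 dienoic acid
Product: 24 tert-butyldimethylsilyl (4R,4aS,5R,8S)-4-(3,3-diethoxyprop-1-en-2-yl)-8-{[(2E,4E,6R,8S)-6,8-dimethyldeca-2,4-dienoyl]oxy}-4a-methyl-2-oxo-2,3,4,4a,5,6,7,8-octahydronaphthalene-5-carboxylate, via silyl ester 22 (not isolated), via mixed anhydride 23 (not isolated)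
Conditions: 13, TBSCl (1.05 equiv), Et3N, CH2Cl2, 0 °C; 21, 2,4,6-trichlorobenzoyl chloride, Et3N, toluene, rt; combined, DMAP, toluene, rt
Reagents that add atoms: tert-butyldimethylsilyl chloride, CC(C)(C)[Si](C)(C)Cl
Why: The acid is silylated much faster than the hindered axial alcohol, so Yamaguchi esterification then acylates only the C8 hydroxyl, with retention at C8.

Step 15
Reactants: 24 silyl ester acetal
Product: 25 (4R,4aS,5R,8S)-8-{[(2E,4E,6R,8S)-6,8-dimethyldeca-2,4-dienoyl]oxy}-4a-methyl-2-oxo-4-(3-oxoprop-1-en-2-yl)-2,3,4,4a,5,6,7,8-octahydronaphthalene-5-carboxylic acid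
Conditions: 1 M HCl, THF, 0 °C → rt
Reagents that add atoms: water, O
Why: Mild aqueous acid hydrolyses the silyl ester and the diethyl acetal, releasing the carboxylic acid and the 2-substituted acrolein without touching the esters or the enone.

**Compound list**
1 | but-3-en-2-one | CC(=O)C=C | starting material
2 | 2-(tert-butyldimethylsilyloxy)buta-1,3-diene | C=CC(=C)O[Si](C)(C)C(C)(C)C | intermediate
3 | (R)-(−)-carvone | CC1=CC[C@H](CC1=O)C(C)=C | starting material
4 | (4aR,7R,8aS)-2-(tert-butyldimethylsilyloxy)-4a-methyl-7-(prop-1-en-2-yl)-4,4a,6,7,8,8a-hexahydronaphthalen-5(1H)-one | C1C=C(O[Si](C)(C)C(C)(C)C)C[C@@H]2C[C@@H](C(C)=C)CC(=O)[C@@]21C | intermediate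
5 | (4aR,7R,8aS)-2-(tert-butyldimethylsilyloxy)-4a-methyl-7-(prop-1-en-2-yl)-1,4,4a,7,8,8a-hexahydronaphthalen-5-yl trifluoromethanesulfonate | C1C=C(O[Si](C)(C)C(C)(C)C)C[C@@H]2C[C@@H](C(C)=C)C=C(OS(=O)(=O)C(F)(F)F)[C@@]21C | intermediate
6 | methyl (4aR,7R,8aS)-2-(tert-butyldimethylsilyloxy)-4a-methyl-7-(prop-1-en-2-yl)-1,4,4a,7,8,8a-hexahydronaphthalene-5-carboxylate | C1C=C(O[Si](C)(C)C(C)(C)C)C[C@@H]2C[C@@H](C(C)=C)C=C(C(=O)OC)[C@@]21C | intermediate
7 | methyl (4aR,5R,7R,8aS)-2-(tert-butyldimethylsilyloxy)-4a-methyl-7-(prop-1-en-2-yl)-1,4,4a,5,6,7,8,8a-octahydronaphthalene-5-carboxylate | C1C=C(O[Si](C)(C)C(C)(C)C)C[C@@H]2C[C@@H](C(C)=C)C[C@@H](C(=O)OC)[C@@]21C | intermediate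
8 | (4aR,5R,7R,8aS)-4a-methyl-2-oxo-7-(prop-1-en-2-yl)decahydronaphthalene-5-carboxylic acid | C1CC(=O)C[C@@H]2C[C@@H](C(C)=C)C[C@@H](C(=O)O)[C@@]21C | intermediate
9 | (4aR,5R,8aS)-4a-methyl-2-oxodecahydronaphthalene-5-carboxylic acid | C1CC(=O)C[C@@H]2CCC[C@@H](C(=O)O)[C@@]21C | intermediate
10 | (4aS,5R)-4a-methyl-2-oxo-2,4a,5,6,7,8-hexahydronaphthalene-5-carboxylic acid | C1=CC(=O)C=C2CCC[C@@H](C(=O)O)[C@@]21C | intermediate
11 | tert-butyldimethylsilyl (4aS,5R)-2-(tert-butyldimethylsilyloxy)-4a-methyl-4a,5,6,7-tetrahydronaphthalene-5-carboxylate | C1=CC(O[Si](C)(C)C(C)(C)C)=CC2=CCC[C@@H](C(=O)O[Si](C)(C)C(C)(C)C)[C@@]21C | intermediate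
12 | (4aS,5R,8S)-8-hydroxy-4a-methyl-2-oxo-2,4a,5,6,7,8-hexahydronaphthalene-5-carboxylic acid | C1=CC(=O)C=C2[C@@H](O)CC[C@@H](C(=O)O)[C@@]21C | intermediate
13 | (4R,4aS,5R,8S)-4-(3,3-diethoxyprop-1-en-2-yl)-8-hydroxy-4a-methyl-2-oxo-2,3,4,4a,5,6,7,8-octahydronaphthalene-5-carboxylic acid | CCOC(OCC)C(=C)[C@@H]1CC(=O)C=C2[C@@H](O)CC[C@@H](C(=O)O)[C@@]21C | intermediate
14 | methyl (R)-lactate | COC(=O)[C@@H](C)O | starting material
15 | methyl (R)-2-(trifluoromethanesulfonyloxy)propanoate | COC(=O)[C@@H](C)OS(=O)(=O)C(F)(F)F | intermediate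
16 | (S)-1-bromo-2-methylbutane | BrC[C@@H](C)CC | starting material
17 | (S)-2-methylbutylmagnesium bromide | Br[Mg]C[C@@H](C)CC | intermediate
18 | methyl (2R,4S)-2,4-dimethylhexanoate | COC(=O)[C@H](C)C[C@@H](C)CC | intermediate
19 | (2R,4S)-2,4-dimethylhexanal | O=C[C@H](C)C[C@@H](C)CC | intermediate
20 | ethyl (2E,4E,6R,8S)-6,8-dimethyldeca-2,4-dienoate | CCOC(=O)/C=C/C=C/[C@H](C)C[C@@H](C)CC | intermediate
21 | (2E,4E,6R,8S)-6,8-dimethyldeca-2,4-dienoic acid | OC(=O)/C=C/C=C/[C@H](C)C[C@@H](C)CC | intermediate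
22 | tert-butyldimethylsilyl (4R,4aS,5R,8S)-4-(3,3-diethoxyprop-1-en-2-yl)-8-hydroxy-4a-methyl-2-oxo-2,3,4,4a,5,6,7,8-octahydronaphthalene-5-carboxylate | CCOC(OCC)C(=C)[C@@H]1CC(=O)C=C2[C@@H](O)CC[C@@H](C(=O)O[Si](C)(C)C(C)(C)C)[C@@]21C | intermediate
23 | (2E,4E,6R,8S)-6,8-dimethyldeca-2,4-dienoic 2,4,6-trichlorobenzoic anhydride | O=C(OC(=O)c1c(Cl)cc(Cl)cc1Cl)/C=C/C=C/[C@H](C)C[C@@H](C)CC | intermediate
24 | tert-butyldimethylsilyl (4R,4aS,5R,8S)-4-(3,3-diethoxyprop-1-en-2-yl)-8-{[(2E,4E,6R,8S)-6,8-dimethyldeca-2,4-dienoyl]oxy}-4a-methyl-2-oxo-2,3,4,4a,5,6,7,8-octahydronaphthalene-5-carboxylate | CCOC(OCC)C(=C)[C@@H]1CC(=O)C=C2[C@@H](OC(=O)/C=C/C=C/[C@H](C)C[C@@H](C)CC)CC[C@@H](C(=O)O[Si](C)(C)C(C)(C)C)[C@@]21C | intermediate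
25 | (4R,4aS,5R,8S)-8-{[(2E,4E,6R,8S)-6,8-dimethyldeca-2,4-dienoyl]oxy}-4a-methyl-2-oxo-4-(3-oxoprop-1-en-2-yl)-2,3,4,4a,5,6,7,8-octahydronaphthalene-5-carboxylic acid (CNP0235609.2) | C=C(C=O)[C@@H]1CC(=O)C=C2[C@@H](OC(=O)/C=C/C=C/[C@H](C)C[C@@H](C)CC)CC[C@@H](C(=O)O)[C@@]21C | target

**Step count**
Total: 15 steps (steps 1–9 and 14–15 on the decalin line, steps 10–13 for the side chain). Longest linear sequence: 11 steps (1, 2, 3, 4, 5, 6, 7, 8, 9, 14, 15).

**The three steps most likely to fail**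

Step 7 (double dehydrogenation with IBX; risk of incomplete or over-oxidation). The fallback sets out from 9 and returns at 10, replacing direct dehydrogenation by two Saegusa–Ito oxidations. Compound 9 is converted with TMSCl, NaI and Et3N in MeCN into trimethylsilyl (4aR,5R,8aS)-4a-methyl-2-(trimethylsilyloxy)-3,4,4a,5,6,7,8,8a-octahydronaphthalene-5-carboxylate F1; the cis-fused ketone enolises toward C1. Pd(OAc)2 in MeCN then gives (4aS,5R)-4a-methyl-2-oxo-2,3,4,4a,5,6,7,8-octahydronaphthalene-5-carboxylic acid F2 after aqueous work-up. Kinetic enolisation at C3 with LiN(i-Pr)2 (2.2 equiv) and TMSCl gives trimethylsilyl (4aS,5R)-4a-methyl-2-(trimethylsilyloxy)-4,4a,5,6,7,8-hexahydronaphthalene-5-carboxylate F3, and a second Pd(OAc)2 oxidation delivers 10.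

Step 8 (γ-hydroxylation; risk of poor facial selectivity at C8).

Step 9 (functionalised cuprate on an unprotected hydroxy acid). The fallback sets out from 12 and returns at 25, using a more robust hydroxymethylvinyl synthon and a late allylic oxidation.
- The cuprate from 2-bromo-3-(tert-butyldimethylsilyloxy)prop-1-ene (n-BuLi, CuI) adds to 12 to give (4R,4aS,5R,8S)-4-[3-(tert-butyldimethylsilyloxy)prop-1-en-2-yl]-8-hydroxy-4a-methyl-2-oxo-2,3,4,4a,5,6,7,8-octahydronaphthalene-5-carboxylic acid F4.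
- TBSCl/Et3N gives its tert-butyldimethylsilyl ester F5, and acylation with 23/DMAP gives tert-butyldimethylsilyl (4R,4aS,5R,8S)-4-[3-(tert-butyldimethylsilyloxy)prop-1-en-2-yl]-8-{[(2E,4E,6R,8S)-6,8-dimethyldeca-2,4-dienoyl]oxy}-4a-methyl-2-oxo-2,3,4,4a,5,6,7,8-octahydronaphthalene-5-carboxylate F6.
- 1 M HCl in THF removes both silyl groups to give (4R,4aS,5R,8S)-8-{[(2E,4E,6R,8S)-6,8-dimethyldeca-2,4-dienoyl]oxy}-4-(3-hydroxyprop-1-en-2-yl)-4a-methyl-2-oxo-2,3,4,4a,5,6,7,8-octahydronaphthalene-5-carboxylic acid F7, and MnO2 oxidises the allylic alcohol to 25.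

**Further compounds**
F1 | step 7 | trimethylsilyl (4aR,5R,8aS)-4a-methyl-2-(trimethylsilyloxy)-3,4,4a,5,6,7,8,8a-octahydronaphthalene-5-carboxylate | C1CC(O[Si](C)(C)C)=C[C@@H]2CCC[C@@H](C(=O)O[Si](C)(C)C)[C@@]21C
F2 | step 7 | (4aS,5R)-4a-methyl-2-oxo-2,3,4,4a,5,6,7,8-octahydronaphthalene-5-carboxylic acid | C1CC(=O)C=C2CCC[C@@H](C(=O)O)[C@@]21C
F3 | step 7 | trimethylsilyl (4aS,5R)-4a-methyl-2-(trimethylsilyloxy)-4,4a,5,6,7,8-hexahydronaphthalene-5-carboxylate | C1C=C(O[Si](C)(C)C)C=C2CCC[C@@H](C(=O)O[Si](C)(C)C)[C@@]21C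
F4 | step 9 | (4R,4aS,5R,8S)-4-[3-(tert-butyldimethylsilyloxy)prop-1-en-2-yl]-8-hydroxy-4a-methyl-2-oxo-2,3,4,4a,5,6,7,8-octahydronaphthalene-5-carboxylic acid | CC(C)(C)[Si](C)(C)OCC(=C)[C@@H]1CC(=O)C=C2[C@@H](O)CC[C@@H](C(=O)O)[C@@]21C
F5 | step 9 | tert-butyldimethylsilyl (4R,4aS,5R,8S)-4-[3-(tert-butyldimethylsilyloxy)prop-1-en-2-yl]-8-hydroxy-4a-methyl-2-oxo-2,3,4,4a,5,6,7,8-octahydronaphthalene-5-carboxylate | CC(C)(C)[Si](C)(C)OCC(=C)[C@@H]1CC(=O)C=C2[C@@H](O)CC[C@@H](C(=O)O[Si](C)(C)C(C)(C)C)[C@@]21C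
F6 | step 9 | tert-butyldimethylsilyl (4R,4aS,5R,8S)-4-[3-(tert-butyldimethylsilyloxy)prop-1-en-2-yl]-8-{[(2E,4E,6R,8S)-6,8-dimethyldeca-2,4-dienoyl]oxy}-4a-methyl-2-oxo-2,3,4,4a,5,6,7,8-octahydronaphthalene-5-carboxylate | CC(C)(C)[Si](C)(C)OCC(=C)[C@@H]1CC(=O)C=C2[C@@H](OC(=O)/C=C/C=C/[C@H](C)C[C@@H](C)CC)CC[C@@H](C(=O)O[Si](C)(C)C(C)(C)C)[C@@]21C
F7 | step 9 | (4R,4aS,5R,8S)-8-{[(2E,4E,6R,8S)-6,8-dimethyldeca-2,4-dienoyl]oxy}-4-(3-hydroxyprop-1-en-2-yl)-4a-methyl-2-oxo-2,3,4,4a,5,6,7,8-octahydronaphthalene-5-carboxylic acid | OCC(=C)[C@@H]1CC(=O)C=C2[C@@H](OC(=O)/C=C/C=C/[C@H](C)C[C@@H](C)CC)CC[C@@H](C(=O)O)[C@@]21C
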